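Oak's product slowed to a crawl: it gained 0.5 percentage points of the charge between 2.00 min and 2.50 min, with 70.3% of the charge not yet product.

| setting | oak | birch | flask |
|---|---|---|---|
| left-handed substrate | 28 mM | 44 mM | 20 mM |
| right-handed substrate | 28 mM | 44 mM | 20 mM |
| gas | 2.3 mM (held) | 2.3 mM (held) | 2.3 mM (held) |
| free catalyst | 1.5 mM | 1.5 mM | 1.5 mM |
| impurity | 0.19 mM | 0.19 mM | 0.19 mM |
| remark | run made earlier | run made earlier |  |
| time |  |  | 3.0 min |

- oak (time / min: left-handed product / %, right-handed product / %): 0.167: 3.4, 1.4; 0.500: 8.9, 3.7; 0.833: 13.9, 5.9; 1.33: 18.2, 8.1; 2.00: 20.4, 8.8; 2.50: 20.6, 9.1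
- birch (time / min: left-handed product / %, right-handed product / %): 0.417: 4.9, 2.3; 0.833: 9.9, 4.3; 1.33: 13.7, 5.9; 1.50: 14.3, 6.2; 2.00: 15.7, 6.3; 2.50: 16.9, 7.1

(each reading ± 0.3 percentage points)

- free catalyst is single-handed; left-handed substrate and right-handed substrate are mirror images of each other, charged as a racemate, each of them at the stated concentration
- what was read earlier has a scatter of 0.3 percentage points, one standard deviation
- at the start none of the gas is in solution
- an excess is below zero if the other one leads

* excess of left-handed product over right-handed product in the product at 20 s
* excess of left-handed product over right-handed product in the product at 3.0 min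
* part of the left-handed substrate and right-handed substrate charged together that has reacted at 3.0 min

Through that slowing I saw no common drift in the product. From 0.833 min to the last reading, oak's excess went from 40.4% to 38.7%, while birch's went the other way, from 39.4% to 40.8%. So I froze the excess, left minus right over their sum, and pooled the last readings of both runs into a frozen excess of 39.7%, my value at both asked times. I reckoned no conversion.

The forecast gave 42% at 20 s, 38% at 3.0 min and a conversion of 33%, with a selectivity it judged “does not depend on concentration”. Its excess falls between the two times, and mine stays flat.

The flask gave 39.5%, 38.9% and 34.8%, within the forecast's tolerance.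

    reagent + free catalyst + left-handed substrate → free catalyst + left-handed product (k = 16000 M⁻² s⁻¹)
    reagent + free catalyst + right-handed substrate → free catalyst + right-handed product (k = 6700 M⁻² s⁻¹)
    left-handed substrate ⇌ right-handed substrate (k = 0.0290 s⁻¹)
    gas ⇌ reagent, rate k4*(csat - [reagent]) (kL = 0.150 s⁻¹)
    free catalyst + impurity → spent catalyst A (k = 7800 M⁻¹ s⁻¹)
    free catalyst → spent catalyst B (k = 0.0320 s⁻¹)

The flask ran as a dynamic kinetic resolution: the excess of right-handed over left-handed substrate was 3.44% at 0.750 min and 0.158% at 3.00 min, and the forward half-life of left-handed substrate, 0.40 min, is short against 3.0 min. A run with half the left-handed substrate, other amounts as they are, ended at 30.7%, below both the forecast and my value.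

For the neighbour charged with 3.8 mM of free catalyst, 39.7% and that neighbour's computed reacted part of 52.1% put left-handed product at 36.4%. The computed flask gave an excess of 37.8% and 35.9% of left-handed product.

The data were computed for an exercise.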